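**Retrosynthetic overview**

- Numbering: ring A (seven-membered) is C1(=O)–C2(Me)=C3–C4(O-acyl)–C5(H)–C6(Me)–C7H2 and ring B (five-membered) is C5–C6–C8–C9–C10(OH)(i-Pr). The route rests on the 1,5-relationship of the C1 and C10 oxygens across C7–C6–C5 (a De Mayo retron) and on the C4 oxygen next to C5 as the stereochemical lever.
- Late disconnections: the C4–O ester (protected p-coumaric acid), C2=C3 (Saegusa–Ito), and C10–i-Pr (organocerium addition while C1 is masked as the C1–O–C4 transannular methyl ketal).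
- Key disconnection: C5–C6 and C7–C1 by intramolecular enol–alkene [2+2] photocycloaddition, then C1–C5 by retro-aldol. Ring B closes first, the cyclobutane second, and ring A then arises by expansion of the starting cyclopentane (C1–C5).
- The photosubstrate is a 2-(4-methylpent-4-enoyl)cyclopentanone carrying the C2 methyl and C4 silyloxy groups. It comes from commercial (R)-4-silyloxycyclopentenone by α-methylation, hydrogenation and soft C5-acylation.

Key step: step 6

Remark: the skeleton numbering above is used for all intermediates; C2 (epimerisable, α to C1) is carried as a mixture of epimers and written without a descriptor until it becomes sp2 in step 13; diketone 7 is drawn as its ring-enol tautomer.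

**Route**

Step 1
Reactants: 1 (R)-4-(tert-butyldimethylsilyloxy)cyclopent-2-en-1-one
Product: 2 (R)-4-(tert-butyldimethylsilyloxy)-2-iodocyclopent-2-en-1-one
Conditions: I2, pyridine, CH2Cl2, 0 °C to rt
Reagents that add atoms: iodine, II
Why: Johnson α-iodination of an enone (conjugate addition of pyridine, iodination of the enolate, loss of pyridinium) functionalises C2 and leaves the C4 stereocentre untouched.

Step 2
Reactants: 2 (R)-4-(tert-butyldimethylsilyloxy)-2-iodocyclopent-2-en-1-one
Product: 3 (R)-4-(tert-butyldimethylsilyloxy)-2-methylcyclopent-2-en-1-one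
Conditions: Me4Sn, PdCl2(PhCN)2 (cat.), AsPh3, CuI, NMP, 80 °C
Reagents that add atoms: tetramethylstannane, C[Sn](C)(C)C
Why: Stille coupling of the α-iodoenone installs the C2 methyl group under neutral conditions, which avoids base-induced loss of the C4 silyloxy group.

Step 3
Reactants: 3 (R)-4-(tert-butyldimethylsilyloxy)-2-methylcyclopent-2-en-1-one
Product: 4 (4S)-4-(tert-butyldimethylsilyloxy)-2-methylcyclopentan-1-one (C2 epimers)
Conditions: H2 (1 atm), Pd/C (palladium on carbon), EtOAc, rt
Reagents that add atoms: none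
Why: Catalytic hydrogenation saturates C2=C3 with hydrogen delivered anti to the silyloxy group; the C2 centre so formed is immaterial, and the C4 descriptor changes from R to S only because C3 loses CIP rank.

Step 4
Reactants: 5 4-methylpent-4-enoic acid
Product: 6 1-(1H-benzotriazol-1-yl)-4-methylpent-4-en-1-one
Conditions: 1H-benzotriazole, EDC·HCl, CH2Cl2, 0 °C to rt
Reagents that add atoms: 1H-benzotriazole, c1ccc2[nH]nnc2c1
Why: Carbodiimide-mediated N-acylation gives a stable N-acylbenzotriazole without exposing the 1,1-disubstituted alkene to HCl, as acid chloride formation would.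

Step 5
Reactants: 4 (4S)-4-(tert-butyldimethylsilyloxy)-2-methylcyclopentan-1-one; 6 1-(1H-benzotriazol-1-yl)-4-methylpent-4-en-1-one
Product: 7 1-[(5S)-5-(tert-butyldimethylsilyloxy)-2-hydroxy-3-methylcyclopent-1-en-1-yl]-4-methylpent-4-en-1-one (ring-enol form of the 2-acylcyclopentanone)
Conditions: MgBr2·OEt2 (2.5 equiv), i-Pr2NEt (3 equiv), CH2Cl2, rt; cold aqueous citric acid work-up
Reagents that add atoms: none
Why: Soft-enolisation crossed-Claisen C-acylation acylates the C5 methylene, because only that product is an enolisable 1,3-diketone and is drained as its magnesium chelate (C2 acylation would give a quaternary, non-enolisable product), and the weakly basic medium holds back E1cB loss of the C4 silyloxy group.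

Step 6
Reactants: 7 1-[(5S)-5-(tert-butyldimethylsilyloxy)-2-hydroxy-3-methylcyclopent-1-en-1-yl]-4-methylpent-4-en-1-one
Product: 10 (4S,5S,6R)-4-(tert-butyldimethylsilyloxy)-2,6-dimethylbicyclo[5.3.0]decane-1,10-dione (trans-fused; skeleton numbering), via tricyclic cyclobutanol 8 (not isolated), via C10 enol 9 (not isolated)
Conditions: hν (λ about 300 nm, Pyrex), degassed cyclohexane, 0.01 M, 15 °C; then rt in the dark
Reagents that add atoms: none
Why: Excitation of the chelated enol of 7 (reacting as the ring enol C5=C1–OH conjugated to C10=O) leads through its triplet to 5-exo (1,5; rule of five) bonding of C5 to the inner alkene carbon C6, which closes ring B, and the C1/C7 1,4-biradical collapses to the cis-fused cyclobutanol 8; this strained aldol undergoes retro-aldol cleavage of C1–C5, so that ring A is formed by expansion of the cyclopentane into a cycloheptanone, and enol 9 ketonises to 10. The closest known reaction type is the intramolecular De Mayo reaction of 2-(pent-4-enoyl)cyclopentanones to bicyclo[5.3.0]decane-1,10-diones. C6 is set in the first bond: the C10–C9–C8 tether holds the alkene over C5 and the adjacent C4 silyloxy group shields one enol face, so that C6 bonds anti to it and the 4S,6R relationship results. C5 is set only in the ketonisation of 9, where the proton must arrive syn to the C4–O bond (anti to the C6 methyl) to give the trans-fused 5S epimer with C10 anti to the silyloxy group, a preference that equilibration through the enol should support but that the substrate does not enforce. The step needs straight (not crossed) regiochemistry, which the three-atom C5-to-C6 tether secures, and strictly neutral, base-free conditions so that neither 7 nor 10 loses silanol by β-elimination.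

Step 7
Reactants: 10 (4S,5S,6R)-4-(tert-butyldimethylsilyloxy)-2,6-dimethylbicyclo[5.3.0]decane-1,10-dione
Product: 12 (1S,4S,5S,6R)-1-methoxy-2,6-dimethyl-1,4-epoxybicyclo[5.3.0]decan-10-one (bridged methyl ketal; skeleton numbering), via hydroxy diketone 11 (not isolated)
Conditions: CSA (0.1 equiv), MeOH, 0 °C to rt; Et3N quench
Reagents that add atoms: methanol, CO
Why: Acid-catalysed methanolysis of the secondary silyl ether frees C4–OH, which closes transannularly onto the methanol-derived C1 oxocarbenium ion as a five-membered mixed ketal (8-oxabicyclo[3.2.1]octane), whereas the hindered C10 cyclopentanone has no such partner and stays free; the bridge fixes the C1 configuration.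

Step 8
Reactants: 12 (1S,4S,5S,6R)-1-methoxy-2,6-dimethyl-1,4-epoxybicyclo[5.3.0]decan-10-one
Product: 13 (1S,4S,5S,6R,10R)-1-methoxy-2,6-dimethyl-10-(propan-2-yl)-1,4-epoxybicyclo[5.3.0]decan-10-ol
Conditions: i-PrMgCl, anhydrous CeCl3, THF, −78 to 0 °C
Reagents that add atoms: isopropylmagnesium chloride, CC(C)[Mg]Cl
Why: Imamoto organocerium addition (low basicity, little enolisation or β-hydride reduction) to the only free carbonyl; the reagent should attack C10 from the face of H5, anti to the angular C6 methyl and to the C4 branch, which gives the 10R carbinol with the isopropyl group cis to H5.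

Step 9
Reactants: 13 (1S,4S,5S,6R,10R)-1-methoxy-2,6-dimethyl-10-(propan-2-yl)-1,4-epoxybicyclo[5.3.0]decan-10-ol
Product: 14 (4S,5S,6R,10R)-4,10-dihydroxy-2,6-dimethyl-10-(propan-2-yl)bicyclo[5.3.0]decan-1-one (in equilibrium with its bridged hemiketal)
Conditions: PPTS, acetone/H2O, 40 °C
Reagents that add atoms: water, O
Why: Mild acid hydrolysis of the mixed ketal returns the C1 ketone and C4–OH without dehydrating the tertiary C10 alcohol.

Step 10
Reactants: 15 p-coumaric acid
Product: 17 (E)-3-[4-(tert-butyldimethylsilyloxy)phenyl]prop-2-enoic acid, via silyl ester 16 (not isolated)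
Conditions: TBSCl (2.3 equiv), imidazole, DMF, rt; then AcOH, THF/H2O, rt
Reagents that add atoms: tert-butyldimethylsilyl chloride, CC(C)(C)[Si](C)(C)Cl
Why: Silylation of phenol and acid followed by selective hydrolysis of the labile silyl ester leaves the aryl silyl ether (standard phenol protection).

Step 11
Reactants: 14 (4S,5S,6R,10R)-4,10-dihydroxy-2,6-dimethyl-10-(propan-2-yl)bicyclo[5.3.0]decan-1-one; 17 (E)-3-[4-(tert-butyldimethylsilyloxy)phenyl]prop-2-enoic acid
Product: 18 (4S,5S,6R,10R)-10-hydroxy-2,6-dimethyl-1-oxo-10-(propan-2-yl)bicyclo[5.3.0]decan-4-yl (E)-3-[4-(tert-butyldimethylsilyloxy)phenyl]prop-2-enoate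
Conditions: EDC·HCl, DMAP, CH2Cl2, 0 °C to rt
Reagents that add atoms: none
Why: Steglich esterification acylates the secondary C4–OH of the open hydroxy ketone (draining the hemiketal equilibrium), while the tertiary C10–OH is too hindered to react.

Step 12
Reactants: 18 (4S,5S,6R,10R)-10-hydroxy-2,6-dimethyl-1-oxo-10-(propan-2-yl)bicyclo[5.3.0]decan-4-yl (E)-3-[4-(tert-butyldimethylsilyloxy)phenyl]prop-2-enoate
Product: 19 (4S,5S,6R,10R)-2,6-dimethyl-10-(propan-2-yl)-1,10-bis(trimethylsilyloxy)bicyclo[5.3.0]dec-1-en-4-yl (E)-3-[4-(tert-butyldimethylsilyloxy)phenyl]prop-2-enoate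
Conditions: TMSOTf (3 equiv), Et3N (4 equiv), CH2Cl2, 0 °C to rt
Reagents that add atoms: trimethylsilyl triflate, C[Si](C)(C)OS(=O)(=O)C(F)(F)F
Why: Soft enolisation should give mainly the more substituted C1=C2 silyl enol ether and also caps the C10 alcohol; the coumarate has no enolisable position, and any C1=C7 isomer cannot be dehydrogenated (C6 is quaternary) and merely reverts to the ketone.

Step 13
Reactants: 19 (4S,5S,6R,10R)-2,6-dimethyl-10-(propan-2-yl)-1,10-bis(trimethylsilyloxy)bicyclo[5.3.0]dec-1-en-4-yl (E)-3-[4-(tert-butyldimethylsilyloxy)phenyl]prop-2-enoate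
Product: 20 (4S,5S,6R,10R)-2,6-dimethyl-1-oxo-10-(propan-2-yl)-10-(trimethylsilyloxy)bicyclo[5.3.0]dec-2-en-4-yl (E)-3-[4-(tert-butyldimethylsilyloxy)phenyl]prop-2-enoate
Conditions: Pd(OAc)2 (1.1 equiv), MeCN, rt
Reagents that add atoms: none
Why: Saegusa–Ito oxidation (palladation at C2, β-hydride elimination of H3) gives the C2=C3 enone, the only α,β-desaturation that the C1 ketone allows.

Step 14
Reactants: 20 (4S,5S,6R,10R)-2,6-dimethyl-1-oxo-10-(propan-2-yl)-10-(trimethylsilyloxy)bicyclo[5.3.0]dec-2-en-4-yl (E)-3-[4-(tert-butyldimethylsilyloxy)phenyl]prop-2-enoate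
Product: 21 (4S,5S,6R,10R)-10-hydroxy-2,6-dimethyl-1-oxo-10-(propan-2-yl)bicyclo[5.3.0]dec-2-en-4-yl (E)-3-(4-hydroxyphenyl)prop-2-enoate (CNP0310968.1)
Conditions: HF·pyridine, pyridine/THF, 0 °C to rt
Reagents that add atoms: none
Why: Buffered fluoride cleaves the aryl silyl ether and the tertiary trimethylsilyl ether without base that could hydrolyse the ester or attack the γ-acyloxy enone.

**Compound list**

1 | (R)-4-(tert-butyldimethylsilyloxy)cyclopent-2-en-1-one | O=C1C=C[C@H](O[Si](C)(C)C(C)(C)C)C1 | starting material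
2 | (R)-4-(tert-butyldimethylsilyloxy)-2-iodocyclopent-2-en-1-one | O=C1C(I)=C[C@H](O[Si](C)(C)C(C)(C)C)C1 | intermediate
3 | (R)-4-(tert-butyldimethylsilyloxy)-2-methylcyclopent-2-en-1-one | CC1=C[C@H](O[Si](C)(C)C(C)(C)C)CC1=O | intermediate
4 | (4S)-4-(tert-butyldimethylsilyloxy)-2-methylcyclopentan-1-one (C2 epimers) | CC1C[C@H](O[Si](C)(C)C(C)(C)C)CC1=O | intermediate
5 | 4-methylpent-4-enoic acid | CC(=C)CCC(O)=O | starting material
6 | 1-(1H-benzotriazol-1-yl)-4-methylpent-4-en-1-one | CC(=C)CCC(=O)n1nnc2ccccc12 | intermediate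
7 | 1-[(5S)-5-(tert-butyldimethylsilyloxy)-2-hydroxy-3-methylcyclopent-1-en-1-yl]-4-methylpent-4-en-1-one (ring-enol form; photosubstrate) | CC1C[C@H](O[Si](C)(C)C(C)(C)C)C(C(=O)CCC(C)=C)=C1O | intermediate
8 | tricyclic cyclobutanol photoadduct (cyclobutane C1–C5–C6–C7 cis-fused to the C1–C5 ring and to ring B, anti to the C4 silyl ether; C1–OH, C10=O) | CC1C[C@H](O[Si](C)(C)C(C)(C)C)[C@@]23C(=O)CC[C@]2(C)C[C@@]13O | intermediate
9 | (4S,6R)-4-(tert-butyldimethylsilyloxy)-10-hydroxy-2,6-dimethylbicyclo[5.3.0]dec-5(10)-en-1-one (C10 enol) | CC1C[C@H](O[Si](C)(C)C(C)(C)C)C2=C(O)CC[C@]2(C)CC1=O | intermediate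
10 | (4S,5S,6R)-4-(tert-butyldimethylsilyloxy)-2,6-dimethylbicyclo[5.3.0]decane-1,10-dione (trans-fused) | CC1C[C@H](O[Si](C)(C)C(C)(C)C)[C@@H]2[C@](C)(CCC2=O)CC1=O | intermediate
11 | (4S,5S,6R)-4-hydroxy-2,6-dimethylbicyclo[5.3.0]decane-1,10-dione | CC1C[C@H](O)[C@@H]2[C@](C)(CCC2=O)CC1=O | intermediate
12 | (1S,4S,5S,6R)-1-methoxy-2,6-dimethyl-1,4-epoxybicyclo[5.3.0]decan-10-one (bridged methyl ketal) | CC1C[C@@H]2O[C@@]1(OC)C[C@@]3(C)CCC(=O)[C@H]23 | intermediate
13 | (1S,4S,5S,6R,10R)-1-methoxy-2,6-dimethyl-10-(propan-2-yl)-1,4-epoxybicyclo[5.3.0]decan-10-ol | CC1C[C@@H]2O[C@@]1(OC)C[C@@]3(C)CC[C@@](O)(C(C)C)[C@H]23 | intermediate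
14 | (4S,5S,6R,10R)-4,10-dihydroxy-2,6-dimethyl-10-(propan-2-yl)bicyclo[5.3.0]decan-1-one | CC1C[C@H](O)[C@@H]2[C@](C)(CC[C@@]2(O)C(C)C)CC1=O | intermediate
15 | p-coumaric acid | OC(=O)/C=C/c1ccc(O)cc1 | starting material
16 | tert-butyldimethylsilyl (E)-3-[4-(tert-butyldimethylsilyloxy)phenyl]prop-2-enoate | CC(C)(C)[Si](C)(C)OC(=O)/C=C/c1ccc(O[Si](C)(C)C(C)(C)C)cc1 | intermediate
17 | (E)-3-[4-(tert-butyldimethylsilyloxy)phenyl]prop-2-enoic acid | OC(=O)/C=C/c1ccc(O[Si](C)(C)C(C)(C)C)cc1 | intermediate
18 | (4S,5S,6R,10R)-10-hydroxy-2,6-dimethyl-1-oxo-10-(propan-2-yl)bicyclo[5.3.0]decan-4-yl (E)-3-[4-(tert-butyldimethylsilyloxy)phenyl]prop-2-enoate | CC1C[C@H](OC(=O)/C=C/c2ccc(O[Si](C)(C)C(C)(C)C)cc2)[C@@H]2[C@](C)(CC[C@@]2(O)C(C)C)CC1=O | intermediate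
19 | (4S,5S,6R,10R)-2,6-dimethyl-10-(propan-2-yl)-1,10-bis(trimethylsilyloxy)bicyclo[5.3.0]dec-1-en-4-yl (E)-3-[4-(tert-butyldimethylsilyloxy)phenyl]prop-2-enoate | C[Si](C)(C)OC1=C(C)C[C@H](OC(=O)/C=C/c2ccc(O[Si](C)(C)C(C)(C)C)cc2)[C@@H]2[C@](C)(CC[C@@]2(O[Si](C)(C)C)C(C)C)C1 | intermediate
20 | (4S,5S,6R,10R)-2,6-dimethyl-1-oxo-10-(propan-2-yl)-10-(trimethylsilyloxy)bicyclo[5.3.0]dec-2-en-4-yl (E)-3-[4-(tert-butyldimethylsilyloxy)phenyl]prop-2-enoate | CC1=C[C@H](OC(=O)/C=C/c2ccc(O[Si](C)(C)C(C)(C)C)cc2)[C@@H]2[C@](C)(CC[C@@]2(O[Si](C)(C)C)C(C)C)CC1=O | intermediate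
21 | (4S,5S,6R,10R)-10-hydroxy-2,6-dimethyl-1-oxo-10-(propan-2-yl)bicyclo[5.3.0]dec-2-en-4-yl (E)-3-(4-hydroxyphenyl)prop-2-enoate (CNP0310968.1) | CC1=C[C@H](OC(=O)/C=C/c2ccc(O)cc2)[C@@H]2[C@](C)(CC[C@@]2(O)C(C)C)CC1=O | target

**Step count**

Total step count: 14 (steps 4 and 10 prepare the two side fragments).
Longest linear sequence: 12 steps (1 → 2 → 3 → 4 → 7 → 10 → 12 → 13 → 14 → 18 → 19 → 20 → 21; steps 1, 2, 3, 5, 6, 7, 8, 9, 11, 12, 13, 14).

**Steps most likely to fail**

1. Step 6. The ketonisation of enol 9 may deliver the proton to C5 anti to the silyloxy group, so that the cis-fused C5 epimer dominates; loss of silanol by β-elimination is the second hazard. The fallback sets out from 7 and comes back at 12; it moves the C5 decision out of the flexible seven-membered ring and into the rigid bridged ketal. The irradiation is run as before and the cis-fused diketone F1, alone or mixed with 10, is taken through the CSA/MeOH step to the cis-fused bridged ketal F2. TMSOTf/Et3N in CH2Cl2 at rt (thermodynamic conditions) should convert F2, and any 12 present, into the common tetrasubstituted C10=C5 trimethylsilyl enol ether F3; a C10=C9 isomer would simply return the ketone and be recycled. MeLi (THF, 0 °C) releases the lithium enolate, which is protonated at −78 °C with 2,6-di-tert-butylphenol. In the half-chair of the 8-oxabicyclo[3.2.1]octane the proton should enter C5 axially, on the face of the oxygen bridge and anti to the axial C6 methyl and the C2–C3 bridge, which gives the trans-fused ketal ketone 12.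

2. Step 5. The magnesium enolate or the diketonate may expel silanolate from C4 (E1cB), or acylation may stray to C2 or to oxygen. The fallback sets out from 4 and comes back at 7; it never generates a free enolate above −78 °C. LDA in the presence of TMSCl (THF, −78 °C, internal quench) traps the kinetic C5 enolate at once as the C1=C5 trimethylsilyl enol ether F4. Acid 5 is reduced with LiAlH4 to 4-methylpent-4-en-1-ol F5 and oxidised (Swern) to 4-methylpent-4-enal F6. Mukaiyama aldol addition of F4 to F6 (BF3·OEt2, CH2Cl2, −78 °C) gives the β-hydroxy ketone F7 as a mixture of diastereomers, and Dess–Martin periodinane (NaHCO3, CH2Cl2) oxidises it to 7 under neutral conditions.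

3. Step 8. The hindered C10 ketone may be reduced by β-hydride transfer from the secondary organometallic, or merely enolised, instead of undergoing addition. The fallback sets out from 12 and comes back at 13. Isopropenylmagnesium bromide with CeCl3 (THF, −78 °C), an sp2 nucleophile that is smaller and cannot transfer hydride, should give the isopropenyl carbinol F8 with the same facial preference, and hydrogenation of its 1,1-disubstituted alkene (H2, PtO2, EtOAc) gives 13.

**Further compounds**

F1 | step 6 | (4S,5R,6R)-4-(tert-butyldimethylsilyloxy)-2,6-dimethylbicyclo[5.3.0]decane-1,10-dione (cis-fused diketone) | CC1C[C@H](O[Si](C)(C)C(C)(C)C)[C@H]2[C@](C)(CCC2=O)CC1=O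
F2 | step 6 | (1S,4S,5R,6R)-1-methoxy-2,6-dimethyl-1,4-epoxybicyclo[5.3.0]decan-10-one (cis-fused bridged ketal) | CC1C[C@@H]2O[C@@]1(OC)C[C@@]3(C)CCC(=O)[C@@H]23
F3 | step 6 | (1S,4S,6R)-1-methoxy-2,6-dimethyl-10-(trimethylsilyloxy)-1,4-epoxybicyclo[5.3.0]dec-5(10)-ene (C10=C5 trimethylsilyl enol ether) | CC1C[C@@H]2O[C@@]1(OC)C[C@@]3(C)CCC(O[Si](C)(C)C)=C23
F4 | step 5 | (4S)-4-(tert-butyldimethylsilyloxy)-2-methyl-1-(trimethylsilyloxy)cyclopent-1(5)-ene (C1=C5 trimethylsilyl enol ether of 4) | CC1C[C@H](O[Si](C)(C)C(C)(C)C)C=C1O[Si](C)(C)C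
F5 | step 5 | 4-methylpent-4-en-1-ol | CC(=C)CCCO
F6 | step 5 | 4-methylpent-4-enal | CC(=C)CCC=O
F7 | step 5 | (4S)-4-(tert-butyldimethylsilyloxy)-5-(1-hydroxy-4-methylpent-4-enyl)-2-methylcyclopentan-1-one (aldol; diastereomer mixture) | CC1C[C@H](O[Si](C)(C)C(C)(C)C)C(C(O)CCC(C)=C)C1=O
F8 | step 8 | isopropenyl analogue of 13: 1-methoxy-2,6-dimethyl-10-(prop-1-en-2-yl)-1,4-epoxybicyclo[5.3.0]decan-10-ol (same spatial arrangement as 13; descriptor at C10 becomes S) | CC1C[C@@H]2O[C@@]1(OC)C[C@@]3(C)CC[C@@](O)(C(C)=C)[C@H]23
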